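In a one-step world of first order the fraction of free monomer left is exp(−Θ), where the dimensionless exposure Θ is rate constant times time. One number then gives the outcome, so I test that on the runs.

| setting | beta | alpha | flask |
|---|---|---|---|
| free monomer | 0.050 M (in portions, 4) | 0.20 M (in portions, 4) | 0.10 M (in portions, 4) |
| initiator | 1 mM | 1 mM | 1.0 mM |
| remark | run made earlier; portions every 1.5 min | run made earlier; portions every 1.5 min | the portions of free monomer follow each other after 1.5 min, the first at the start |
| time |  |  | 30 min |

| run | time / min | free monomer / % | monomer in chains / % |
|---|---|---|---|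
| beta | 3.00 | 48 | 3 |
| beta | 8.00 | 91 | 8 |
| beta | 15.0 | 70 | 31 |
| beta | 25.0 | 40 | 59 |
| alpha | 2.00 | 46 | 0 |
| alpha | 4.00 | 72 | 6 |
| alpha | 10.0 | 73 | 31 |
| alpha | 25.0 | 21 | 79 |

(standard deviation of a reading: 2 percentage points)

1. part of the free monomer gone at 30 min
2. the monomer in chains standing at 30 min, as a percentage of the free monomer charged

The last portion goes in at 4.50 min, so I use later readings. At 25.0 min, free monomer and chains sum to 99.0 % in the beta run and 100 % in the alpha run, so what goes stands in chains.

The test fails. The beta run's rate constant reads 0.0375 min⁻¹ early and 0.0560 min⁻¹ late, rising, and the alpha run's late value is higher, 0.0831 min⁻¹. This points to a second concentration that grows with time and charge.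

So I build Θ from readings. The flask's charge equals the geometric mean of the other two, so I take geometric means:

exposure at 25.0 min = 1.20

late rate constant = 0.0682 min⁻¹

Θ = 1.54

This Θ, the flask's exposure at the asked time, leaves a fraction 21.5 %, so I commit to 78.5 % gone and the same in chains.

The forecast gives 81 % gone and 80 % in chains, on the ground that “The first-order rate is not constant but rises with time”. Its conversion stands 2.5 percentage points above my figure.

The flask gives 78.8 % gone and 78.8 % in chains, an exposure of 1.55 against my 1.54.

    free monomer + living end → monomer in chains + living end, rate k1*[living end]*[free monomer] (k = 1.30 M⁻¹ s⁻¹)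
    free monomer + initiator → living end + monomer in chains (k = 0.0250 M⁻¹ s⁻¹)
    initiator → spent initiator (k = 2.80 × 10⁻⁶ s⁻¹)

In the flask, from 4.50 min to 30.0 min, initiator falls from 71.7 % to 8.94 % of its own charge while the living end rises from 2.83 × 10⁻⁴ M to 9.09 × 10⁻⁴ M. Meanwhile in the flask free monomer enters chains on the living end, a pseudo-first-order step reaching 0.0709 min⁻¹ at 30.0 min. Carrying Θ at 0.0682 min⁻¹ to 80 min gives 4.95, a free fraction of 0.708 %. The neighbouring flask, read at that time, holds 0.55 % free monomer.

The earlier runs and the new flask come from a simulation for an exercise, noise included.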